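**Retrosynthetic overview**

1. The target is (3S,5R,9S,10R,13S)-labd-7-ene-3,15-diyl diformate. The end game is diformylation of the 3β,15-diol, hydride reduction of a C3 ketone, and Birch-type reductive methylation of a ring A enone (C3=O, C4=C5), which sets the trans C5–H and completes the C4 gem-dimethyl group.
2. Key disconnection: ring B is opened at C5–C6 and at C7=C8. C6–C7 comes from vinyltriphenylphosphonium bromide, C5 is the iodine-bearing sp2 carbon of a ring A vinyl iodide, and C8 is a methyl ketone on C9.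
3. Enabling feature: in ring B the C6 methylene sits on the ring-fusion carbon C5, and the C7=C8 bond ends at the methyl-bearing C8, which is 1,4 to C5 through C10–C9. A C5 radical and a C8 methyl ketone can therefore be bridged by one vinylphosphonium unit (radical addition, then intramolecular Wittig). Keeping C5 sp2 (C4=C5) avoids creating that stereocentre, flanked by C4 and the quaternary C10, by an intermolecular attack.
4. Precursor: the C9/C10 stereodiad comes from an iridium-catalysed branched allylic alkylation of a ring A vinylogous-ester enolate with an (S)-citronellol-derived allylic carbonate (C11–C16, C13). Carbonyl transposition then gives the C5 iodide and Wacker oxidation the C8 ketone.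
5. Ring order: ring A is bought (vinylogous ester of 2-methylcyclohexane-1,3-dione); ring B is closed in the key step.

Key step: step 9

Remark: labdane numbering is used throughout (C1–C10 decalin, C11–C16 side chain, C17 on C8, C20 on C10), and 3-ethoxy-2-methylcyclohex-2-en-1-one is taken as a purchasable compound.

**Route**

Step 1
Reactants: 1 3-ethoxy-2-methylcyclohex-2-en-1-one
Product: 2 3-ethoxy-2,6-dimethylcyclohex-2-en-1-one (racemic)
Conditions: LiN(iPr)2, THF, −78 °C; MeI, −78 to 0 °C
Reagents that add atoms: iodomethane, CI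
Why: Kinetic deprotonation of the vinylogous ester occurs only at the α′ carbon (the future C10) and the lithium enolate is C-methylated (Stork–Danheiser alkylation), the new centre being racemic and erased in step 2.

Step 2
Reactants: 2 3-ethoxy-2,6-dimethylcyclohex-2-en-1-one
Product: 3 1-ethoxy-2,4-dimethyl-3-(trimethylsilyloxy)cyclohexa-1,3-diene
Conditions: LiN(iPr)2, THF, −78 °C; Me3SiCl; non-aqueous work-up
Reagents that add atoms: chlorotrimethylsilane, C[Si](C)(C)Cl
Why: A second kinetic α′-deprotonation followed by O-silylation (enol silane formation) gives the cross-conjugated silyl dienol ether that serves as the latent tetrasubstituted enolate, with no stereocentre left.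

Step 3
Reactants: 4 (S)-citronellol [(3S)-3,7-dimethyloct-6-en-1-ol]
Product: 5 (3S)-3,7-dimethyl-1-(triisopropylsilyloxy)oct-6-ene
Conditions: iPr3SiCl, imidazole, DMF, rt
Reagents that add atoms: chlorotriisopropylsilane, CC(C)[Si](Cl)(C(C)C)C(C)C
Why: Standard silylation of the primary alcohol gives an ether that should survive fluoride catalysis, dissolving metal and mild acid, and the C13 stereocentre is carried over unchanged from (S)-citronellol.

Step 4
Reactants: 5 (3S)-3,7-dimethyl-1-(triisopropylsilyloxy)oct-6-ene; 6 allyl methyl carbonate (excess)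
Product: 7 methyl (2E,6S)-6-methyl-8-(triisopropylsilyloxy)oct-2-en-1-yl carbonate
Conditions: second-generation Hoveyda–Grubbs catalyst (3 mol %), CH2Cl2, 40 °C
Reagents that add atoms: none
Why: Olefin cross-metathesis of the prenyl-type trisubstituted alkene with the terminal allyl carbonate releases volatile 2-methylpropene and should give mainly the E allylic carbonate.

Step 5
Reactants: 3 1-ethoxy-2,4-dimethyl-3-(trimethylsilyloxy)cyclohexa-1,3-diene; 7 methyl (2E,6S)-6-methyl-8-(triisopropylsilyloxy)oct-2-en-1-yl carbonate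
Product: 8 (6R)-3-ethoxy-2,6-dimethyl-6-[(3S,6S)-6-methyl-8-(triisopropylsilyloxy)oct-1-en-3-yl]cyclohex-2-en-1-one
Conditions: [Ir(cod)Cl]2 (2 mol %), BINOL-derived N,N-bis(1-phenylethyl)phosphoramidite (4 mol %, the enantiomer that gives the 9S centre), KF and 18-crown-6 (10 mol % each), THF, 35 °C
Reagents that add atoms: none
Why: In this iridium-catalysed branched-selective asymmetric allylic alkylation the fluoride-released enolate attacks the substituted terminus of the allyl–iridium complex, the chiral catalyst fixing C9 (S) and, through the preferred open transition state of the prochiral tetrasubstituted enolate, the adjacent quaternary C10 (R).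

Step 6
Reactants: 8 (6R)-3-ethoxy-2,6-dimethyl-6-[(3S,6S)-6-methyl-8-(triisopropylsilyloxy)oct-1-en-3-yl]cyclohex-2-en-1-one
Product: 10 (4R)-3-iodo-2,4-dimethyl-4-[(3S,6S)-6-methyl-8-(triisopropylsilyloxy)oct-1-en-3-yl]cyclohex-2-en-1-one, via chloro enone 9 (not isolated)
Conditions: (COCl)2, CH2Cl2, 0 °C to rt; solvent exchange; NaI, MeCN, 45 °C
Reagents that add atoms: sodium iodide, [Na+].[I-]
Why: Oxalyl chloride acylates the vinylogous-ester carbonyl oxygen, chloride replaces the activated oxygen at C5 and the ethyl group is lost, so the carbonyl is transposed to C3 and the halogen sits next to the quaternary C10 (Vilsmeier-type chlorination of a vinylogous ester), after which addition–elimination with iodide (Finkelstein-type exchange) gives the vinyl iodide.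

Step 7
Reactants: 10 (4R)-3-iodo-2,4-dimethyl-4-[(3S,6S)-6-methyl-8-(triisopropylsilyloxy)oct-1-en-3-yl]cyclohex-2-en-1-one
Product: 11 (4R)-3-iodo-2,4-dimethyl-4-[(3S,6S)-6-methyl-8-(triisopropylsilyloxy)oct-1-en-3-yl]cyclohex-2-en-1-ol (C1 epimers)
Conditions: NaBH4, CeCl3·7H2O, MeOH, −20 °C
Reagents that add atoms: none
Why: Luche reduction delivers hydride 1,2 to the enone without touching the vinyl iodide or the terminal alkene, and the new carbinol centre (labdane C3) need not be controlled because it is oxidised again in step 10.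

Step 8
Reactants: 11 (4R)-3-iodo-2,4-dimethyl-4-[(3S,6S)-6-methyl-8-(triisopropylsilyloxy)oct-1-en-3-yl]cyclohex-2-en-1-ol
Product: 12 (3R,6S)-3-[(1R)-4-hydroxy-2-iodo-1,3-dimethylcyclohex-2-en-1-yl]-6-methyl-8-(triisopropylsilyloxy)octan-2-one (carbinol epimers)
Conditions: PdCl2 (10 mol %), CuCl, O2 (1 atm), DMF/H2O 7:1, rt
Reagents that add atoms: water, O
Why: Tsuji–Wacker oxidation converts the monosubstituted vinyl group into the methyl ketone with Markovnikov selectivity, the tetrasubstituted iodoalkene being too hindered for hydroxypalladation, and C9 should not epimerise under these near-neutral conditions.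

Step 9
Reactants: 12 (3R,6S)-3-[(1R)-4-hydroxy-2-iodo-1,3-dimethylcyclohex-2-en-1-yl]-6-methyl-8-(triisopropylsilyloxy)octan-2-one; 13 vinyltriphenylphosphonium bromide
Product: 15 (9S,10R,13S)-15-(triisopropylsilyloxy)-19-norlabda-4,7-dien-3-ol (C3 epimers), via ylide 14 (not isolated)
Conditions: fac-Ir(ppy)3 (1 mol %), tetrakis(dimethylamino)ethylene (TDAE, 1.2 equiv), 13 (5 equiv), degassed MeCN, 450 nm LEDs, 25 °C
Reagents that add atoms: none
Why: Proposed new method: the excited iridium photocatalyst, turned over by the two-electron donor TDAE, reduces the C5–I bond of 12 to a vinyl σ-radical that adds to the unsubstituted terminus of 13 (C5–C6), and the resulting α-phosphonio radical is reduced to the non-stabilised ylide 14 (radical–polar crossover) without any acid being formed. The closest known reaction types are the Giese addition of carbon radicals to vinylphosphonium salts followed by Wittig olefination and the polar annulation of carbonyl-bearing nucleophiles with vinyltriphenylphosphonium salts (Schweizer-type); the vinyl radical and the internal ketone are the new elements. Ring B is closed by intramolecular Wittig reaction of the C7 ylide with the C8 methyl ketone through a six-membered ring, which can only give the endocyclic cis C7=C8 bond and places the C17 methyl on C8 without regiochemical ambiguity. No new stereocentre is created, because C5 stays sp2 (C4=C5) and is set in step 11, while C9 and C10 are untouched under these base-free conditions and the C3 hydroxyl is too weak an acid to quench the ylide. The step needs chemoselective reduction of the vinyl iodide beside ketone, alcohol and silyl ether and radical addition faster than hydrogen-atom transfer; the weak C–I bond, the absence of a good hydrogen donor and the large excess of the cationic acceptor should secure this, and the non-conjugated C3 carbinol (instead of an enone) removes the acidic C6 protons that would otherwise expel triphenylphosphine.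

Step 10
Reactants: 15 (9S,10R,13S)-15-(triisopropylsilyloxy)-19-norlabda-4,7-dien-3-ol
Product: 16 (9S,10R,13S)-15-(triisopropylsilyloxy)-19-norlabda-4,7-dien-3-one
Conditions: MnO2 (excess), CH2Cl2, rt
Reagents that add atoms: none
Why: Manganese dioxide oxidises the allylic carbinol to the enone under neutral conditions (allylic oxidation), which should avoid acid- or base-induced migration of the skipped C7=C8 bond into conjugation.

Step 11
Reactants: 16 (9S,10R,13S)-15-(triisopropylsilyloxy)-19-norlabda-4,7-dien-3-one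
Product: 18 (5R,9S,10R,13S)-15-(triisopropylsilyloxy)labd-7-en-3-one, via lithium enolate 17 (not isolated)
Conditions: Li (2.5 equiv), NH3/THF, t-BuOH (1 equiv), −78 °C; isoprene; then MeI, −78 to −33 °C
Reagents that add atoms: iodomethane, CI
Why: Dissolving-metal (Birch-type) reduction of the enone protonates C5 axially on the face opposite the angular C10 methyl, giving the trans ring fusion (5R), and the regiodefined lithium enolate is methylated at C4 to complete the gem-dimethyl group (reductive alkylation), the isolated trisubstituted alkene and the silyl ether being inert.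

Step 12
Reactants: 18 (5R,9S,10R,13S)-15-(triisopropylsilyloxy)labd-7-en-3-one
Product: 19 (3S,5R,9S,10R,13S)-15-(triisopropylsilyloxy)labd-7-en-3-ol
Conditions: NaBH4, MeOH/THF, 0 °C
Reagents that add atoms: none
Why: Borohydride reduction of the 4,4-dimethyl ketone occurs from the less hindered α face (axial attack, away from the axial 4β-methyl) and should give the equatorial 3β-alcohol (3S).

Step 13
Reactants: 19 (3S,5R,9S,10R,13S)-15-(triisopropylsilyloxy)labd-7-en-3-ol
Product: 20 (3S,5R,9S,10R,13S)-labd-7-ene-3,15-diol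
Conditions: Bu4NF, THF, rt
Reagents that add atoms: none
Why: Fluoride-mediated desilylation frees the primary alcohol without affecting the alkene or any stereocentre.

Step 14
Reactants: 20 (3S,5R,9S,10R,13S)-labd-7-ene-3,15-diol
Product: 21 (3S,5R,9S,10R,13S)-labd-7-ene-3,15-diyl diformate (CNP0137609.1)
Conditions: HCO2H (excess), dicyclohexylcarbodiimide, 4-(dimethylamino)pyridine (cat.), CH2Cl2, 0 °C to rt
Reagents that add atoms: formic acid, O=CO
Why: Carbodiimide-mediated (Steglich-type) esterification formylates both the primary and the hindered secondary hydroxyl group under mild, non-acidic conditions that should not isomerise the C7=C8 bond.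

**Compound list**

1 | 3-ethoxy-2-methylcyclohex-2-en-1-one | CCOC1=C(C)C(=O)CCC1 | starting material
2 | 3-ethoxy-2,6-dimethylcyclohex-2-en-1-one (racemic) | CCOC1=C(C)C(=O)C(C)CC1 | intermediate
3 | 1-ethoxy-2,4-dimethyl-3-(trimethylsilyloxy)cyclohexa-1,3-diene | CCOC1=C(C)C(O[Si](C)(C)C)=C(C)CC1 | intermediate
4 | (S)-citronellol | CC(C)=CCC[C@H](C)CCO | starting material
5 | (3S)-3,7-dimethyl-1-(triisopropylsilyloxy)oct-6-ene | CC(C)=CCC[C@H](C)CCO[Si](C(C)C)(C(C)C)C(C)C | intermediate
6 | allyl methyl carbonate | C=CCOC(=O)OC | starting material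
7 | methyl (2E,6S)-6-methyl-8-(triisopropylsilyloxy)oct-2-en-1-yl carbonate | COC(=O)OC/C=C/CC[C@H](C)CCO[Si](C(C)C)(C(C)C)C(C)C | intermediate
8 | (6R)-3-ethoxy-2,6-dimethyl-6-[(3S,6S)-6-methyl-8-(triisopropylsilyloxy)oct-1-en-3-yl]cyclohex-2-en-1-one | O=C1C(C)=C(OCC)CC[C@]1(C)[C@H](C=C)CC[C@H](C)CCO[Si](C(C)C)(C(C)C)C(C)C | intermediate
9 | (4R)-3-chloro-2,4-dimethyl-4-[(3S,6S)-6-methyl-8-(triisopropylsilyloxy)oct-1-en-3-yl]cyclohex-2-en-1-one (not isolated) | ClC1=C(C)C(=O)CC[C@]1(C)[C@H](C=C)CC[C@H](C)CCO[Si](C(C)C)(C(C)C)C(C)C | intermediate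
10 | (4R)-3-iodo-2,4-dimethyl-4-[(3S,6S)-6-methyl-8-(triisopropylsilyloxy)oct-1-en-3-yl]cyclohex-2-en-1-one | IC1=C(C)C(=O)CC[C@]1(C)[C@H](C=C)CC[C@H](C)CCO[Si](C(C)C)(C(C)C)C(C)C | intermediate
11 | (4R)-3-iodo-2,4-dimethyl-4-[(3S,6S)-6-methyl-8-(triisopropylsilyloxy)oct-1-en-3-yl]cyclohex-2-en-1-ol (C1 epimers) | IC1=C(C)C(O)CC[C@]1(C)[C@H](C=C)CC[C@H](C)CCO[Si](C(C)C)(C(C)C)C(C)C | intermediate
12 | (3R,6S)-3-[(1R)-4-hydroxy-2-iodo-1,3-dimethylcyclohex-2-en-1-yl]-6-methyl-8-(triisopropylsilyloxy)octan-2-one (carbinol epimers) | IC1=C(C)C(O)CC[C@]1(C)[C@H](C(C)=O)CC[C@H](C)CCO[Si](C(C)C)(C(C)C)C(C)C | intermediate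
13 | vinyltriphenylphosphonium bromide | C=C[P+](c1ccccc1)(c1ccccc1)c1ccccc1.[Br-] | starting material
14 | triphenylphosphonium ylide at C7 (P=C7H–C6H2–C5, ketone at C8; not isolated) | c1ccccc1P(c1ccccc1)(c1ccccc1)=CCC1=C(C)C(O)CC[C@]1(C)[C@H](C(C)=O)CC[C@H](C)CCO[Si](C(C)C)(C(C)C)C(C)C | intermediate
15 | (9S,10R,13S)-15-(triisopropylsilyloxy)-19-norlabda-4,7-dien-3-ol (C3 epimers) | CC1=CCC2=C(C)C(O)CC[C@]2(C)[C@H]1CC[C@H](C)CCO[Si](C(C)C)(C(C)C)C(C)C | intermediate
16 | (9S,10R,13S)-15-(triisopropylsilyloxy)-19-norlabda-4,7-dien-3-one | CC1=CCC2=C(C)C(=O)CC[C@]2(C)[C@H]1CC[C@H](C)CCO[Si](C(C)C)(C(C)C)C(C)C | intermediate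
17 | lithium (5R,9S,10R,13S)-15-(triisopropylsilyloxy)-19-norlabda-3,7-dien-3-olate (not isolated) | CC1=CC[C@H]2C(C)=C([O-])CC[C@]2(C)[C@H]1CC[C@H](C)CCO[Si](C(C)C)(C(C)C)C(C)C.[Li+] | intermediate
18 | (5R,9S,10R,13S)-15-(triisopropylsilyloxy)labd-7-en-3-one | CC1=CC[C@H]2C(C)(C)C(=O)CC[C@]2(C)[C@H]1CC[C@H](C)CCO[Si](C(C)C)(C(C)C)C(C)C | intermediate
19 | (3S,5R,9S,10R,13S)-15-(triisopropylsilyloxy)labd-7-en-3-ol | CC1=CC[C@H]2C(C)(C)[C@@H](O)CC[C@]2(C)[C@H]1CC[C@H](C)CCO[Si](C(C)C)(C(C)C)C(C)C | intermediate
20 | (3S,5R,9S,10R,13S)-labd-7-ene-3,15-diol | CC1=CC[C@H]2C(C)(C)[C@@H](O)CC[C@]2(C)[C@H]1CC[C@H](C)CCO | intermediate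
21 | (3S,5R,9S,10R,13S)-labd-7-ene-3,15-diyl diformate | CC1=CC[C@H]2C(C)(C)[C@@H](OC=O)CC[C@]2(C)[C@H]1CC[C@H](C)CCOC=O | target

**Step count and risks**

Total step count: 14. Longest linear sequence: 12 steps (steps 1, 2 and 5–14, from 1 to 21; the citronellol branch, steps 3–4, is equally long up to the union).

Steps most likely to fail:

1. Step 9 (key step, proposed new method). The vinyl radical may be quenched by hydrogen-atom transfer (from the medium, or by 1,5-translocation from the acetyl methyl or C12) before it adds, and the ylide may add to excess vinylphosphonium salt instead of closing the ring. The fallback uses known chemistry and sets out from 12. A Stille coupling with allyltributylstannane (Pd(PPh3)4, CuI, DMF, 45 °C) would give (3R,6S)-3-[(1R)-4-hydroxy-1,3-dimethyl-2-(prop-2-en-1-yl)cyclohex-2-en-1-yl]-6-methyl-8-(triisopropylsilyloxy)octan-2-one F1. Wittig methylenation of its ketone (Ph3P=CH2, THF, −78 to 0 °C) would give (4R)-2,4-dimethyl-4-[(3S,6S)-2,6-dimethyl-8-(triisopropylsilyloxy)oct-1-en-3-yl]-3-(prop-2-en-1-yl)cyclohex-2-en-1-ol F2. Ring-closing metathesis with second-generation Grubbs catalyst (CH2Cl2, 40 °C) would then form C7=C8 and come back to the route at 15.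

2. Step 5. Facial discrimination of the prochiral tetrasubstituted enolate (C10) may be poor, or linear allylation may compete. The fallback forms the quaternary centre by substrate control instead and sets out from 1. LiN(iPr)2/Me3SiCl would give 1-ethoxy-2-methyl-3-(trimethylsilyloxy)cyclohexa-1,3-diene F3. The same iridium-catalysed allylation with 7, now at an unsubstituted α′ carbon, would give 3-ethoxy-2-methyl-6-[(3S,6S)-6-methyl-8-(triisopropylsilyloxy)oct-1-en-3-yl]cyclohex-2-en-1-one F4 with C9 fixed by the catalyst. α′-Methylation (LiN(iPr)2, MeI) should then proceed under allylic 1,3-strain control: with C9–H eclipsing the enolate double bond, methyl iodide is expected to enter syn to the vinyl group and anti to the alkyl chain, which is the required relative configuration. The fallback comes back at 8.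

3. Step 6. Halide exchange at the hindered C5 may be slow, or hydrolysis to the 1,3-dione may erase the regiochemical definition. The fallback avoids the vinyl halide altogether and sets out from 8. Tsuji–Wacker oxidation (PdCl2, CuCl, O2, DMF/H2O) would give (6R)-3-ethoxy-2,6-dimethyl-6-[(3R,6S)-6-methyl-2-oxo-8-(triisopropylsilyloxy)octan-3-yl]cyclohex-2-en-1-one F5. Methylenation of the ketone (Ph3P=CH2) would give (6R)-3-ethoxy-2,6-dimethyl-6-[(3S,6S)-2,6-dimethyl-8-(triisopropylsilyloxy)oct-1-en-3-yl]cyclohex-2-en-1-one F6. 1,2-Addition of allylmagnesium bromide (CeCl3, THF, −78 °C) to the vinylogous-ester carbonyl and dilute-acid work-up (Stork–Danheiser transposition) would give (4R)-2,4-dimethyl-4-[(3S,6S)-2,6-dimethyl-8-(triisopropylsilyloxy)oct-1-en-3-yl]-3-(prop-2-en-1-yl)cyclohex-2-en-1-one F7. Ring-closing metathesis (second-generation Grubbs catalyst) would come back at 16, bypassing steps 6–10.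

**Further compounds**

F1 | step 9 | (3R,6S)-3-[(1R)-4-hydroxy-1,3-dimethyl-2-(prop-2-en-1-yl)cyclohex-2-en-1-yl]-6-methyl-8-(triisopropylsilyloxy)octan-2-one | C=CCC1=C(C)C(O)CC[C@]1(C)[C@H](C(C)=O)CC[C@H](C)CCO[Si](C(C)C)(C(C)C)C(C)C
F2 | step 9 | (4R)-2,4-dimethyl-4-[(3S,6S)-2,6-dimethyl-8-(triisopropylsilyloxy)oct-1-en-3-yl]-3-(prop-2-en-1-yl)cyclohex-2-en-1-ol | C=CCC1=C(C)C(O)CC[C@]1(C)[C@H](C(C)=C)CC[C@H](C)CCO[Si](C(C)C)(C(C)C)C(C)C
F3 | step 5 | 1-ethoxy-2-methyl-3-(trimethylsilyloxy)cyclohexa-1,3-diene | CCOC1=C(C)C(O[Si](C)(C)C)=CCC1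
F4 | step 5 | 3-ethoxy-2-methyl-6-[(3S,6S)-6-methyl-8-(triisopropylsilyloxy)oct-1-en-3-yl]cyclohex-2-en-1-one (C6 epimers) | O=C1C(C)=C(OCC)CCC1[C@H](C=C)CC[C@H](C)CCO[Si](C(C)C)(C(C)C)C(C)C
F5 | step 6 | (6R)-3-ethoxy-2,6-dimethyl-6-[(3R,6S)-6-methyl-2-oxo-8-(triisopropylsilyloxy)octan-3-yl]cyclohex-2-en-1-one | O=C1C(C)=C(OCC)CC[C@]1(C)[C@H](C(C)=O)CC[C@H](C)CCO[Si](C(C)C)(C(C)C)C(C)C
F6 | step 6 | (6R)-3-ethoxy-2,6-dimethyl-6-[(3S,6S)-2,6-dimethyl-8-(triisopropylsilyloxy)oct-1-en-3-yl]cyclohex-2-en-1-one | O=C1C(C)=C(OCC)CC[C@]1(C)[C@H](C(C)=C)CC[C@H](C)CCO[Si](C(C)C)(C(C)C)C(C)C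
F7 | step 6 | (4R)-2,4-dimethyl-4-[(3S,6S)-2,6-dimethyl-8-(triisopropylsilyloxy)oct-1-en-3-yl]-3-(prop-2-en-1-yl)cyclohex-2-en-1-one | C=CCC1=C(C)C(=O)CC[C@]1(C)[C@H](C(C)=C)CC[C@H](C)CCO[Si](C(C)C)(C(C)C)C(C)C
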